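**Retrosynthetic overview**

1. The target is a (2S)-flavanone (rings A, B, C) carrying a (2E,6R)-6-hydroxy-3,7-dimethylocta-2,7-dienyl chain at C6; it is reached by fluoride desilylation of its tetrakis(silyl) ether, and no ring is formed after the key step.
2. Key disconnection: the C2–C3 bond of ring C, made by asymmetric rhodium-carbenoid C–H insertion of an aryl diazomethyl ketone into the OCH2 group of a simple 4-silyloxy-3-methoxybenzyl aryl ether. Ring C is the only ring the route builds (rings A and B are bought as phloroacetophenone and vanillin), and C2 is set in the same event.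
3. Enabling feature: C2 is both benzylic to ring B and bonded to O1, and O1 (on C8a) sits ortho to the C4 acyl carbon (on C4a) of ring A, so an activated O–CH2–aryl C–H bond lies six atoms from carbenoid carbon C3. The C5 oxygen carries a silyl group with no α C–H, and the chain alkenes are meta to the acyl group.
4. Ring A: C-alkylation of phloroacetophenone (its two ring CH positions are equivalent) puts the chain between two oxygens; the three hydroxyls are then told apart by acidity, chelation and steric shielding (4-O-silyl, 6-O-benzyl, 2-O-silyl).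
5. Side chain: geranyl acetate, Shi epoxidation of the distal alkene (sets 6R), epoxide-to-allylic-alcohol isomerisation, then conversion into the allylic bromide.

Key step: step 13

Assumption: one enantiomer of Rh2(PTTL)4 is taken to insert into the pro-S benzylic C–H bond and so to give the 2S product; a model insertion shows which, and that complex is used in step 13.

Abbreviation: TBS = tert-butyldimethylsilyl.

**Route**

Step 1
Reactants: 1 geranyl acetate
Product: 2 (6R)-6,7-epoxygeranyl acetate
Conditions: D-fructose-derived ketone 1,2:4,5-di-O-isopropylidene-β-D-erythro-2,3-hexodiulo-2,6-pyranose (30 mol %), KHSO5 (as 2KHSO5·KHSO4·K2SO4), K2CO3, Bu4NHSO4, MeCN/CH2(OMe)2, aq. Na2B4O7 buffer (pH 10.5), 0 °C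
Reagents that add atoms: potassium peroxymonosulfate KHSO5, [K+].[O-]S(=O)(=O)OO (the epoxide oxygen, delivered through the dioxirane of the ketone catalyst)
Why: Shi epoxidation: the electrophilic chiral dioxirane should oxidise the electron-richer distal trisubstituted alkene in preference to the one deactivated by the allylic acetate, and its spiro transition state sets the (R)-configured oxirane carbon under catalyst control.

Step 2
Reactants: 2 (6R)-6,7-epoxygeranyl acetate
Product: 3 (2E,6R)-6-hydroxy-3,7-dimethylocta-2,7-dien-1-yl acetate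
Conditions: Al(OiPr)3 (1 equiv), toluene, 110 °C; aqueous work-up
Reagents that add atoms: none
Why: Aluminium-alkoxide-promoted epoxide-to-allylic-alcohol isomerisation: the Lewis acid activates the oxirane, the tertiary C–O bond breaks and a proton is taken from a geminal methyl group in a cyclic syn-elimination, so the isopropenyl carbinol forms with the secondary C–O bond, and hence the (R) centre, untouched.

Step 3
Reactants: 3 (2E,6R)-6-hydroxy-3,7-dimethylocta-2,7-dien-1-yl acetate
Product: 4 (2E,6R)-6-(TBS-oxy)-3,7-dimethylocta-2,7-dien-1-yl acetate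
Conditions: TBSCl, imidazole, DMF, 23 °C
Reagents that add atoms: tert-butyldimethylsilyl chloride, CC(C)(C)[Si](C)(C)Cl
Why: Imidazole-assisted silyl ether formation masks the secondary allylic alcohol for the phenolate alkylation, the Mitsunobu reaction and the carbenoid step.

Step 4
Reactants: 4 (2E,6R)-6-(TBS-oxy)-3,7-dimethylocta-2,7-dien-1-yl acetate
Product: 5 (2E,6R)-6-(TBS-oxy)-3,7-dimethylocta-2,7-dien-1-ol
Conditions: K2CO3 (cat.), MeOH, 0 → 23 °C
Reagents that add atoms: none
Why: Base-catalysed transesterification (methanolysis) removes the primary acetate while the secondary silyl ether is stable.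

Step 5
Reactants: 5 (2E,6R)-6-(TBS-oxy)-3,7-dimethylocta-2,7-dien-1-ol
Product: 6 (2E,6R)-1-bromo-6-(TBS-oxy)-3,7-dimethylocta-2,7-diene
Conditions: CBr4, PPh3, CH2Cl2, 0 °C; used without storage
Reagents that add atoms: carbon tetrabromide, BrC(Br)(Br)Br
Why: Appel reaction: the alkoxyphosphonium ion of the primary allylic alcohol is displaced by bromide in an SN2 fashion without moving the (E)-alkene, and the neutral conditions spare the silyl ether.

Step 6
Reactants: 7 vanillin
Product: 8 4-(TBS-oxy)-3-methoxybenzaldehyde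
Conditions: TBSCl, imidazole, CH2Cl2, 23 °C
Reagents that add atoms: tert-butyldimethylsilyl chloride, CC(C)(C)[Si](C)(C)Cl
Why: Imidazole-assisted silylation of the phenol; the silyl ether later serves as the electron-donating para substituent that activates the benzylic C–H bond.

Step 7
Reactants: 8 4-(TBS-oxy)-3-methoxybenzaldehyde
Product: 9 [4-(TBS-oxy)-3-methoxyphenyl]methanol
Conditions: NaBH4, MeOH, 0 °C
Reagents that add atoms: none
Why: Hydride reduction of the aldehyde to the benzylic alcohol; the aryl silyl ether should survive a short reaction at 0 °C.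

Step 8
Reactants: 10 2,4,6-trihydroxyacetophenone (3 equiv); 6 (2E,6R)-1-bromo-6-(TBS-oxy)-3,7-dimethylocta-2,7-diene
Product: 11 3-C-alkylated 2,4,6-trihydroxyacetophenone
Conditions: K2CO3, acetone, 56 °C
Reagents that add atoms: none
Why: Phenolate C-alkylation: the phloroglucinol-type anion of 10 reacts as a vinylogous enolate at ring carbon with the primary allylic bromide (SN2, alkene geometry kept), and because the two ring CH positions of 10 are equivalent only one mono-C-alkylated constitution can form, with the chain between two oxygens; excess 10 limits double alkylation.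

Step 9
Reactants: 11 3-C-alkylated 2,4,6-trihydroxyacetophenone
Product: 12 4-O-TBS ether of 11
Conditions: TBSCl (1.05 equiv), imidazole, CH2Cl2/DMF, 0 °C
Reagents that add atoms: tert-butyldimethylsilyl chloride, CC(C)(C)[Si](C)(C)Cl
Why: Selective silyl ether formation: the hydroxyl para to the acetyl group is the most acidic and the only one not held in a hydrogen bond to the carbonyl, so it should be silylated first.

Step 10
Reactants: 12 4-O-TBS ether of 11; 9 [4-(TBS-oxy)-3-methoxyphenyl]methanol
Product: 13 6-O-benzylated 2-hydroxyacetophenone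
Conditions: PPh3, DIAD, THF, 0 → 23 °C
Reagents that add atoms: none
Why: Mitsunobu etherification: of the two chelated ortho hydroxyls the one next to the ring CH is far less hindered than the one flanked by the side chain and the acetyl group, so the benzyl group should go onto the oxygen that becomes O1.

Step 11
Reactants: 13 6-O-benzylated 2-hydroxyacetophenone
Product: 14 fully protected methyl ketone
Conditions: TBSOTf, 2,6-lutidine, CH2Cl2, −40 → 0 °C
Reagents that add atoms: tert-butyldimethylsilyl trifluoromethanesulfonate, CC(C)(C)[Si](C)(C)OS(=O)(=O)C(F)(F)F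
Why: Silyl ether formation with the highly electrophilic silyl triflate caps the remaining hindered, chelated phenol; a silyl group is chosen here because it offers the later carbenoid no C–H bond α to oxygen.

Step 12
Reactants: 14 fully protected methyl ketone
Product: 16 aryl diazomethyl ketone, via trifluoroacetyl diketone 15 (not isolated)
Conditions: LiN(SiMe3)2, THF, −78 °C; CF3CO2CH2CF3, −78 °C; aq. NH4Cl; then 4-acetamidobenzenesulfonyl azide, Et3N, H2O, MeCN, 23 °C
Reagents that add atoms: 4-acetamidobenzenesulfonyl azide, CC(=O)Nc1ccc(cc1)S(=O)(=O)N=[N+]=[N-] (the two nitrogen atoms of 16); 2,2,2-trifluoroethyl trifluoroacetate, FC(F)(F)COC(=O)C(F)(F)F (the trifluoroacetyl group of intermediate 15 only)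
Why: Detrifluoroacetylative (Regitz-type) diazo transfer: the lithium enolate of the methyl ketone, formed and trapped at −78 °C, gives the activated 1,3-diketone 15, which takes the diazo group from the sulfonyl azide and loses the trifluoroacetyl group as the N-acylsulfonamide under mild amine base that the aryl silyl ethers should tolerate.

Step 13
Reactants: 16 aryl diazomethyl ketone
Product: 17 (2S)-tetrakis(TBS)-protected flavanone
Conditions: Rh2(PTTL)4 (dirhodium tetrakis[N-phthaloyl-tert-leucinate], 2 mol %, the enantiomer that delivers the 2S configuration), CH2Cl2, 4 Å molecular sieves, 0 °C, slow addition of 16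
Reagents that add atoms: none
Why: Loss of N2 from 16 at the divalent rhodium centre should give an electrophilic acyl carbenoid at C3, which inserts into a benzylic C–H bond of the OCH2-aryl group held ortho to the acyl group on ring A through a concerted, hydride-transfer-like three-centre transition state that forms the C3–C2 bond with retention at carbon. The closest known reaction type is the chiral dirhodium tetracarboxylate-catalysed intramolecular C–H insertion of ortho-alkoxyaryl diazo ketones, which gives 2-substituted chroman-4-ones. Ring C is closed as a six-membered ring by 1,6-insertion, through a six-membered cyclic transition state made up of the carbenoid carbon, the C4 carbonyl carbon, C4a, C8a, O1 and the benzylic carbon. The new stereocentre C2 is set by the catalyst, whose chiral carboxylate pocket should select the pro-S of the two diastereotopic benzylic hydrogens and so give the 2S product, the side-chain carbinol centre being too remote to interfere. The step needs site selectivity for this C–H bond over oxonium-ylide formation at O1 (followed by 1,2-benzyl shift), over attack at the other ortho substituent and over cyclopropanation: the C–H bond is doubly activated (α to oxygen, benzylic to the electron-rich 4-silyloxy-3-methoxyphenyl ring), O1 is a weakly basic aryl ether oxygen conjugated to the acylated ring, the C5 oxygen carries a bulky silyl group with no α C–H, and the two alkenes sit on a chain meta to the acyl group and cannot reach the carbenoid intramolecularly. Slow addition keeps the diazo ketone dilute and should suppress carbene dimerisation and intermolecular cyclopropanation.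

Step 14
Reactants: 17 (2S)-tetrakis(TBS)-protected flavanone
Product: 18 target flavanone CNP0170928.2
Conditions: HF·pyridine, pyridine, THF, 0 → 23 °C
Reagents that add atoms: none
Why: Fluoride-mediated desilylation under buffered, weakly acidic conditions frees the three phenols and the allylic alcohol without forming phenoxides, so C2 should not epimerise by ring opening and the allylic alcohol and alkenes are not exposed to strong acid.

**Compound list** (TBSO = tert-butyldimethylsilyloxy)

1 | geranyl acetate, (2E)-3,7-dimethylocta-2,6-dien-1-yl acetate | CC(=O)OC/C=C(\C)CCC=C(C)C | starting material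
2 | (2E)-5-[(2R)-3,3-dimethyloxiran-2-yl]-3-methylpent-2-en-1-yl acetate | CC(=O)OC/C=C(\C)CC[C@H]1OC1(C)C | intermediate
3 | (2E,6R)-6-hydroxy-3,7-dimethylocta-2,7-dien-1-yl acetate | C=C(C)[C@H](O)CC/C(C)=C/COC(C)=O | intermediate
4 | (2E,6R)-6-(TBSO)-3,7-dimethylocta-2,7-dien-1-yl acetate | C=C(C)[C@H](O[Si](C)(C)C(C)(C)C)CC/C(C)=C/COC(C)=O | intermediate
5 | (2E,6R)-6-(TBSO)-3,7-dimethylocta-2,7-dien-1-ol | C=C(C)[C@H](O[Si](C)(C)C(C)(C)C)CC/C(C)=C/CO | intermediate
6 | (2E,6R)-1-bromo-6-(TBSO)-3,7-dimethylocta-2,7-diene | C=C(C)[C@H](O[Si](C)(C)C(C)(C)C)CC/C(C)=C/CBr | intermediate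
7 | vanillin, 4-hydroxy-3-methoxybenzaldehyde | COc1cc(C=O)ccc1O | starting material
8 | 4-(TBSO)-3-methoxybenzaldehyde | COc1cc(C=O)ccc1O[Si](C)(C)C(C)(C)C | intermediate
9 | [4-(TBSO)-3-methoxyphenyl]methanol | COc1cc(CO)ccc1O[Si](C)(C)C(C)(C)C | intermediate
10 | 2,4,6-trihydroxyacetophenone | CC(=O)c1c(O)cc(O)cc1O | starting material
11 | 1-{2,4,6-trihydroxy-3-[(2E,6R)-6-(TBSO)-3,7-dimethylocta-2,7-dien-1-yl]phenyl}ethan-1-one | C=C(C)[C@H](O[Si](C)(C)C(C)(C)C)CC/C(C)=C/Cc1c(O)cc(O)c(C(C)=O)c1O | intermediate
12 | 1-{4-(TBSO)-2,6-dihydroxy-3-[(2E,6R)-6-(TBSO)-3,7-dimethylocta-2,7-dien-1-yl]phenyl}ethan-1-one | C=C(C)[C@H](O[Si](C)(C)C(C)(C)C)CC/C(C)=C/Cc1c(O[Si](C)(C)C(C)(C)C)cc(O)c(C(C)=O)c1O | intermediate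
13 | 1-{6-{[4-(TBSO)-3-methoxyphenyl]methoxy}-4-(TBSO)-2-hydroxy-3-[(2E,6R)-6-(TBSO)-3,7-dimethylocta-2,7-dien-1-yl]phenyl}ethan-1-one | C=C(C)[C@H](O[Si](C)(C)C(C)(C)C)CC/C(C)=C/Cc1c(O[Si](C)(C)C(C)(C)C)cc(OCc2ccc(O[Si](C)(C)C(C)(C)C)c(OC)c2)c(C(C)=O)c1O | intermediate
14 | 1-{6-{[4-(TBSO)-3-methoxyphenyl]methoxy}-2,4-bis(TBSO)-3-[(2E,6R)-6-(TBSO)-3,7-dimethylocta-2,7-dien-1-yl]phenyl}ethan-1-one | C=C(C)[C@H](O[Si](C)(C)C(C)(C)C)CC/C(C)=C/Cc1c(O[Si](C)(C)C(C)(C)C)cc(OCc2ccc(O[Si](C)(C)C(C)(C)C)c(OC)c2)c(C(C)=O)c1O[Si](C)(C)C(C)(C)C | intermediate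
15 | 4,4,4-trifluoro-1-{6-{[4-(TBSO)-3-methoxyphenyl]methoxy}-2,4-bis(TBSO)-3-[(2E,6R)-6-(TBSO)-3,7-dimethylocta-2,7-dien-1-yl]phenyl}butane-1,3-dione | C=C(C)[C@H](O[Si](C)(C)C(C)(C)C)CC/C(C)=C/Cc1c(O[Si](C)(C)C(C)(C)C)cc(OCc2ccc(O[Si](C)(C)C(C)(C)C)c(OC)c2)c(C(=O)CC(=O)C(F)(F)F)c1O[Si](C)(C)C(C)(C)C | intermediate (not isolated)
16 | 2-diazo-1-{6-{[4-(TBSO)-3-methoxyphenyl]methoxy}-2,4-bis(TBSO)-3-[(2E,6R)-6-(TBSO)-3,7-dimethylocta-2,7-dien-1-yl]phenyl}ethan-1-one | C=C(C)[C@H](O[Si](C)(C)C(C)(C)C)CC/C(C)=C/Cc1c(O[Si](C)(C)C(C)(C)C)cc(OCc2ccc(O[Si](C)(C)C(C)(C)C)c(OC)c2)c(C(=O)C=[N+]=[N-])c1O[Si](C)(C)C(C)(C)C | intermediate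
17 | (2S)-5,7-bis(TBSO)-2-[4-(TBSO)-3-methoxyphenyl]-6-[(2E,6R)-6-(TBSO)-3,7-dimethylocta-2,7-dien-1-yl]-2,3-dihydro-4H-chromen-4-one | C=C(C)[C@H](O[Si](C)(C)C(C)(C)C)CC/C(C)=C/Cc1c(O[Si](C)(C)C(C)(C)C)cc2c(c1O[Si](C)(C)C(C)(C)C)C(=O)C[C@@H](c1ccc(O[Si](C)(C)C(C)(C)C)c(OC)c1)O2 | intermediate
18 | (2S)-5,7-dihydroxy-2-(4-hydroxy-3-methoxyphenyl)-6-[(2E,6R)-6-hydroxy-3,7-dimethylocta-2,7-dien-1-yl]-2,3-dihydro-4H-chromen-4-one | C=C(C)[C@H](O)CC/C(C)=C/Cc1c(O)cc2c(c1O)C(=O)C[C@@H](c1ccc(O)c(OC)c1)O2 | target

**Step count and risks**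

Total step count: 14 (steps 1–5 side chain, steps 6–7 benzyl alcohol, steps 8–14 main line).
Longest linear sequence: 12 steps (1–5, then 8–14, from geranyl acetate).

Steps most likely to fail:

1. Step 13. Process at risk: the carbenoid may be diverted into oxonium-ylide formation at the ether oxygen followed by 1,2-benzyl shift (ring contraction to a 2-benzylbenzofuranone), or the catalyst may discriminate the two diastereotopic benzylic hydrogens poorly. The fallback sets out from 14 and comes back at 17; it forms the C2–aryl bond on a preformed chromone instead of the C2–C3 bond.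
   - Oxidative removal of the electron-rich benzyl ether of 14 (DDQ, CH2Cl2/pH 7 buffer, 0 °C) should give the free phenol 1-{6-hydroxy-2,4-bis(TBSO)-3-[(2E,6R)-6-(TBSO)-3,7-dimethylocta-2,7-dien-1-yl]phenyl}ethan-1-one F1.
   - Condensation of F1 with Me2NCH(OMe)2 (toluene, 90 °C) should give the enaminone (2E)-3-(dimethylamino)-1-aryl-prop-2-en-1-one F2, which should cyclise with loss of dimethylamine (Me3SiCl, CH2Cl2, 23 °C) to the chromone 5,7-bis(TBSO)-6-[(2E,6R)-6-(TBSO)-3,7-dimethylocta-2,7-dien-1-yl]-4H-chromen-4-one F3.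
   - Separately, 4-bromo-2-methoxyphenol is silylated (TBSCl, imidazole) to (4-bromo-2-methoxyphenoxy)(tert-butyl)dimethylsilane F4 and converted (n-BuLi, B(OiPr)3, THF, −78 °C; aqueous work-up) into [4-(TBSO)-3-methoxyphenyl]boronic acid F5.
   - Asymmetric conjugate addition of F5 to F3 under divalent palladium catalysis (Pd(OCOCF3)2, the enantiomer of the tert-butyl pyridine-oxazoline ligand that delivers the 2S product, NH4PF6, H2O, ClCH2CH2Cl, 60 °C), a known way from chromones to 2-aryl chroman-4-ones, should give 17.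

2. Step 8. Process at risk: the ambident phloroglucinol anion may be alkylated on oxygen or twice on carbon, and the allylic bromide may be lost to SN2′ attack or elimination, so that little mono-C-alkylated ketone forms. The fallback sets out from 6 and comes back at 11; it uses directed ortho-metalation in place of phenolate alkylation.
   - Phloroglucinol is protected (MeOCH2Cl, iPr2NEt, CH2Cl2) as 1,3,5-tris(methoxymethoxy)benzene F6.
   - Lithiation between two acetal oxygens (n-BuLi, THF, 0 °C), transmetalation (CuBr·SMe2, −40 °C) and alkylation with 6 should give tert-butyl{[(3R,6E)-2,6-dimethyl-8-[2,4,6-tris(methoxymethoxy)phenyl]octa-1,6-dien-3-yl]oxy}dimethylsilane F7.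
   - A second lithiation at one of the two equivalent remaining ring positions (n-BuLi, TMEDA, THF, −20 °C) and acylation with N-methoxy-N-methylacetamide should give 1-{2,4,6-tris(methoxymethoxy)-3-[(2E,6R)-6-(TBSO)-3,7-dimethylocta-2,7-dien-1-yl]phenyl}ethan-1-one F8.
   - The three phenolic acetals are removed under conditions expected to spare the secondary silyl ether (NaHSO4·SiO2, CH2Cl2, 23 °C) to give 11.

3. Step 10. Process at risk: etherification at the hindered hydroxyl beside the side chain, or ionisation of the activated benzylic oxyphosphonium intermediate with C-benzylation of the electron-rich ring. The fallback sets out from 9 and 12 and comes back at 13; it uses SN2 alkylation of the potassium phenoxide in place of the redox condensation.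
   - 9 is converted (PBr3, Et2O, 0 °C) into [4-(bromomethyl)-2-methoxyphenoxy](tert-butyl)dimethylsilane F9, used at once.
   - Williamson etherification of 12 with F9 (K2CO3, acetone, 23 °C) should alkylate the less hindered chelated hydroxyl and give 13; the hydroxyl flanked by the chain and the acetyl group is the one such conditions are expected to leave untouched.

**Further compounds**

F1 | step 13 | 1-{6-hydroxy-2,4-bis(TBSO)-3-[(2E,6R)-6-(TBSO)-3,7-dimethylocta-2,7-dien-1-yl]phenyl}ethan-1-one | C=C(C)[C@H](O[Si](C)(C)C(C)(C)C)CC/C(C)=C/Cc1c(O[Si](C)(C)C(C)(C)C)cc(O)c(C(C)=O)c1O[Si](C)(C)C(C)(C)C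
F2 | step 13 | (2E)-3-(dimethylamino)-1-{6-hydroxy-2,4-bis(TBSO)-3-[(2E,6R)-6-(TBSO)-3,7-dimethylocta-2,7-dien-1-yl]phenyl}prop-2-en-1-one | C=C(C)[C@H](O[Si](C)(C)C(C)(C)C)CC/C(C)=C/Cc1c(O[Si](C)(C)C(C)(C)C)cc(O)c(C(=O)/C=C/N(C)C)c1O[Si](C)(C)C(C)(C)C
F3 | step 13 | 5,7-bis(TBSO)-6-[(2E,6R)-6-(TBSO)-3,7-dimethylocta-2,7-dien-1-yl]-4H-chromen-4-one | C=C(C)[C@H](O[Si](C)(C)C(C)(C)C)CC/C(C)=C/Cc1c(O[Si](C)(C)C(C)(C)C)cc2occc(=O)c2c1O[Si](C)(C)C(C)(C)C
F4 | step 13 | (4-bromo-2-methoxyphenoxy)(tert-butyl)dimethylsilane | COc1cc(Br)ccc1O[Si](C)(C)C(C)(C)C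
F5 | step 13 | [4-(TBSO)-3-methoxyphenyl]boronic acid | COc1cc(B(O)O)ccc1O[Si](C)(C)C(C)(C)C
F6 | step 8 | 1,3,5-tris(methoxymethoxy)benzene | COCOc1cc(OCOC)cc(OCOC)c1
F7 | step 8 | tert-butyl{[(3R,6E)-2,6-dimethyl-8-[2,4,6-tris(methoxymethoxy)phenyl]octa-1,6-dien-3-yl]oxy}dimethylsilane | C=C(C)[C@H](O[Si](C)(C)C(C)(C)C)CC/C(C)=C/Cc1c(OCOC)cc(OCOC)cc1OCOC
F8 | step 8 | 1-{2,4,6-tris(methoxymethoxy)-3-[(2E,6R)-6-(TBSO)-3,7-dimethylocta-2,7-dien-1-yl]phenyl}ethan-1-one | C=C(C)[C@H](O[Si](C)(C)C(C)(C)C)CC/C(C)=C/Cc1c(OCOC)cc(OCOC)c(C(C)=O)c1OCOC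
F9 | step 10 | [4-(bromomethyl)-2-methoxyphenoxy](tert-butyl)dimethylsilane | COc1cc(CBr)ccc1O[Si](C)(C)C(C)(C)C
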